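Start from the constants: none is given, so read them off the runs.

| flask | solid substrate | reagent | second substrate | remark | time |
|---|---|---|---|---|---|
| Thursday's | 0.22 M | 0.375 M | 0.15 M | run made earlier |  |
| Friday's | 0.70 M | 0.375 M | 0.15 M | run made earlier |  |
| Tuesday's | 0.15 M | 0.375 M | 0.12 M | run made earlier |  |
| north | 0.15 M | 0.120 M | 0.300 M |  | 50 h |
| west | 0.15 M | 0.375 M | 0.0800 M |  | 50 h |
| north-west | 0.15 M | 0.375 M | 0.150 M |  | 50 h |
| south-east | 0.15 M | 1.50 M | 0.100 M |  | 50 h |
| south | 0.50 M | 0.120 M | 0.0400 M |  | 50 h |
| east | 0.30 M | 0.100 M | 0.500 M |  | 50 h |

- Thursday's (time / h: target / %, solid substrate / %): 4.00: 2, 80; 12.0: 7, 58; 25.0: 19, 42; 40.0: 29, 27; 48.0: 31, 23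
- Friday's (time / h: target / %, solid substrate / %): 4.00: 1, 93; 8.00: 1, 91; 15.0: 3, 88; 25.0: 8, 82; 48.0: 8, 77
- Tuesday's (time / h: target / %, solid substrate / %): 4.00: 4, 73; 12.0: 14, 38; 25.0: 28, 11; 40.0: 43, 0; 48.0: 47, 0

(each reading ± 1.5 percentage points)

* the flasks put in order of amount of target, in percent of the solid substrate charged, best first, at 50 h (north / west / north-west / south-east / south / east)
* the amount of target, in percent of the solid substrate charged of the flask you put first, at 50 h
* the amount of target, in percent of the solid substrate charged of the flask you put last, at 50 h

- as a solid, counted per litre of solution: solid substrate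
- the numbers in the tables scatter by 1.5 percentage points (one standard deviation)
- at the start none of the solid substrate is in solution
- what has only dissolved of solid substrate counts as not reacted
- a reading or a percentage of target counts all its forms, free or not

At 48.0 h, target per litre stands at 0.0682 M in Thursday's run and 0.0705 M in Tuesday's run. Tuesday's run has less second substrate, 0.12 M against 0.15 M, and less solid substrate, 0.15 M against 0.22 M, yet its target is about equal. So I treat second substrate as a rival for reagent, not a partner of target. I also take the rate as pseudo-first-order in free reagent. That order is my assumption, since the three runs share 0.375 M of reagent.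

Two extremes can be done in the head. In the first, second substrate leaves reagent alone, so free reagent equals its charge. In the second, second substrate binds reagent one for one at once, so free reagent is the excess, reagent charge minus second substrate charge, or nothing if that is negative. I use the two as an estimated range for the real flask, not as bounds, since target formation also takes reagent and neither extreme counts that.

Between 12.0 h and 40.0 h, Tuesday's run gains target at 0.00155 M/h, a reading with its scatter. Dividing the reagent charge by this rate gives the reagent time constant τ = 241 h, and dividing the excess by it gives 164 h for the second extreme. Target per litre is then free reagent times time over the time constant, capped by the solid charge.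

South-east exceeds its charge of 0.15 M in both extremes, with 0.311 M and 0.426 M, so I put it first, near 100 %. West spans 51.8 % to 59.9 %, and north-west 45.7 % to 51.8 %. South gives 4.97 %. North and east have negative excess, so I take the middle of nothing and the first extreme: 8.29 % for north and 3.45 % for east. My order is south-east, west, north-west, north, south, east.

The forecast gives north-west > south-east > west > north > east > south, with 55 % (47 % to 63 %) first and 2.5 % (1.5 % to 5 %) last. Its ground differs from mine: “Target lags, pointing to an intermediate”.

The flasks give south-east > west > north-west > north > south > east, from 91.3 % in south-east down to 2.73 % in east.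

    starting material + reagent ⇌ target (K = 8.70 /M, k = 2.60 × 10⁻⁵ /M/s)
    second substrate + reagent ⇌ second product (K = 19.0 /M, k = 4.90 × 10⁻⁵ /M/s)
    solid substrate ⇌ starting material, rate k3*(cs3 - [starting material]) while solid is left; crystals form when [starting material] > cs3 (solubility = 0.110 M, k = 3.30 × 10⁻⁵ /s)
    second substrate + target ⇌ idle adduct, settled at all times (K = 3.30 /M)

South-east stands 36 percentage points above the forecast's top, and it ends with 3.90 % of its second substrate and 84.6 % of its reagent unbound. Now take the neighbour, east with 0.25 M of reagent. Its excess is −0.250 M, so the second extreme gives nothing, while τ gives 17.3 % for the first and 8.63 % for the middle. That flask gives 7.79 %, with 14 % of its reagent unbound.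

(All runs are simulated on assumed constants; noise was put on by code.)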